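## Retrosynthetic overview
1. Last come fluoride release of the C3 acid (2-(trimethylsilyl)ethyl ester) and of O6 (triethylsilyl ether). C13 comes from a chelate-controlled MeMgBr addition to a vinyl ketone. The C11–C12 bond comes from a zinc-catalysed asymmetric aldol of methyl vinyl ketone with the C11 aldehyde.
2. The C6 carbinol comes from a ketoreductase reduction of the bridged C6 ketone from its exo (α) face.
3. The lactone ring (second ring) comes from iodolactonisation of the C2 acid onto the C7=C8 alkene, which fixes C8. The acid comes from a cinnamyl group on C10.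
4. The C9–C11 bond comes from Wittig methylenation of the C9 enone carbonyl and α-face hydroboration. O6 comes from a vinylogous Rubottom oxidation. C10 comes from two α′-alkylations (cinnamyl first, then methyl anti to the C5 substituent).
5. The first stereocentre C5 and the C4–C5 bond come from a catalytic enantioselective Mukaiyama–Michael addition of an isobutyrate silyl ketene acetal to cyclohexenone. The cyclohexenone carbocycle is ring B (first ring).

Assumption and conventions:
- Labdane locants of the target are used for every intermediate. Ring B = C5–C10; C1–C2 = lactone CH2–C=O; C4/C3 = CMe2/CO2H; C11–C16 = side chain; C17 and C20 = methyls on C8 and C10.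
- β is the ring B face that carries C1, C4, C11, O6 and O8 in the target. α is the other face.
- For each chiral catalyst, ligand or enzyme variant named, the antipode meant is the one that gives the drawn configuration.
- TMSE = 2-(trimethylsilyl)ethyl, TBS = tert-butyldimethylsilyl, TES = triethylsilyl, PMB = 4-methoxybenzyl.

## Route

Step 1
Reactants: 1 2-(trimethylsilyl)ethanol; 2 isobutyryl chloride
Product: 3 TMSE 2-methylpropanoate
Conditions: NEt3, DMAP (cat.), CH2Cl2, 0 °C to rt
Reagents that add atoms: none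
Why: Nucleophilic acyl substitution (esterification) installs a fluoride-labile ester that can be removed at the end without acid or base.

Step 2
Reactants: 3 TMSE 2-methylpropanoate
Product: 4 2-methyl-1-(trimethylsilyloxy)-1-[2-(trimethylsilyl)ethoxy]prop-1-ene (silyl ketene acetal)
Conditions: LiN(iPr)2, THF, −78 °C; Me3SiCl
Reagents that add atoms: chlorotrimethylsilane C[Si](C)(C)Cl
Why: O-silylation of the ester lithium enolate gives the tetrasubstituted ketene acetal, which has no E/Z issue.

Step 3
Reactants: 4 silyl ketene acetal; 5 cyclohex-2-en-1-one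
Product: 7 TMSE 2-methyl-2-[(1R)-3-oxocyclohexyl]propanoate, via silyl enol ether 6 (not isolated)
Conditions: (R)-3,3-diphenyl-1-(o-tolyl)tetrahydropyrrolo[1,2-c][1,3,2]oxazaborole·HNTf2 (20 mol%), Ph3PO (25 mol%), toluene, −20 °C; then 1 M HCl, THF
Reagents that add atoms: none
Why: In this catalytic enantioselective Mukaiyama–Michael addition the chiral oxazaborolidinium cation shields one face of the bound enone, so the congested C4–C5 bond and the first stereocentre C5 (C4 unit β) form in one step.

Step 4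
Reactants: 7 keto ester
Product: 8 C8-(phenylselanyl) ketone (C8 epimers)
Conditions: LiN(iPr)2, THF, −78 °C; PhSeBr
Reagents that add atoms: benzeneselenenyl bromide Br[Se]c1ccccc1
Why: Kinetic deprotonation occurs at C8, away from the tert-alkyl-bearing C5, and the enolate is selenenylated (Reich α-selenenylation).

Step 5
Reactants: 8 C8-(phenylselanyl) ketone
Product: 9 C8-methyl-C8-(phenylselanyl) ketone (C8 epimers)
Conditions: LiN(iPr)2, THF/DMPU, −78 to 0 °C; MeI
Reagents that add atoms: iodomethane CI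
Why: Selenium acidifies C8–H, so enolate alkylation places the C17 methyl regiospecifically on C8.

Step 6
Reactants: 9 C8-methyl-C8-(phenylselanyl) ketone
Product: 11 TMSE 2-methyl-2-[(1R)-4-methyl-5-oxocyclohex-3-en-1-yl]propanoate (C9 enone with C7=C8 alkene), via selenoxide 10 (not isolated)
Conditions: 30% H2O2, pyridine, CH2Cl2, 0 °C to rt
Reagents that add atoms: none
Why: Selenoxide syn-elimination gives mainly the endocyclic 2-methyl enone, and C5 is not touched.

Step 7
Reactants: 11 enone; 12 (E)-cinnamyl bromide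
Product: 13 C10-cinnamyl enone (cinnamyl α, trans to the C4 unit)
Conditions: LiN(iPr)2, THF/DMPU, −78 to −20 °C
Reagents that add atoms: none
Why: Kinetic α′-enolate alkylation can only occur at C10; the cinnamyl group serves as a masked CH2CO2H whose internal styrene alkene is slow toward 9-BBN.

Step 8
Reactants: 13 C10-cinnamyl enone
Product: 14 C10-quaternary enone (C20 methyl α; cinnamyl β, cis to the C4 unit)
Conditions: LiN(iPr)2, THF/DMPU, −78 to 0 °C; MeI
Reagents that add atoms: iodomethane CI
Why: In this second α′-enolate alkylation MeI attacks the cross-conjugated enolate anti to the bulky C5 substituent, which sets C10 with C1 and C4 cis.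

Step 9
Reactants: 14 C10-quaternary enone
Product: 15 C9-O-TBS dienol ether (C9=C8 and C7=C6)
Conditions: TBSOTf, NEt3, CH2Cl2, 0 °C
Reagents that add atoms: tert-butyldimethylsilyl triflate CC(C)(C)[Si](C)(C)OS(=O)(=O)C(F)(F)F
Why: Soft enolisation can only remove a γ-proton (C6–H) because C10 is quaternary, so a single extended silyl dienol ether forms.

Step 10
Reactants: 15 dienol ether
Product: 16 6α-hydroxy enone
Conditions: mCPBA, CH2Cl2/hexane, −20 °C; then 1 M HCl, THF
Reagents that add atoms: 3-chloroperbenzoic acid OOC(=O)c1cccc(Cl)c1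
Why: In this vinylogous Rubottom oxidation the peracid attacks the unhindered γ-terminus C6 anti to the C4 unit; this places oxygen on C6 at the alcohol level, so C5 never becomes epimerisable while the ring is monocyclic.

Step 11
Reactants: 16 6α-hydroxy enone
Product: 17 6α-OTBS enone
Conditions: TBSCl, imidazole, DMF, rt
Reagents that add atoms: tert-butyldimethylsilyl chloride CC(C)(C)[Si](C)(C)Cl
Why: Silyl ether formation blocks O6 before the basic and oxidative steps that follow.

Step 12
Reactants: 17 6α-OTBS enone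
Product: 18 C9-methylene diene (C9=C11H2 conjugated with C7=C8)
Conditions: Ph3PCH3Br, KOtBu, toluene, 0 to 90 °C
Reagents that add atoms: methyltriphenylphosphonium bromide C[P+](c1ccccc1)(c1ccccc1)c1ccccc1.[Br-]
Why: Wittig methylenation under forcing conditions suits this hindered carbonyl, which has no α-proton, and brings in C11.

Step 13
Reactants: 18 C9-methylene diene
Product: 20 homoallylic alcohol (C11H2OH β and H9 α), via alkylborane 19 (not isolated)
Conditions: 9-borabicyclo[3.3.1]nonane, THF, rt to 45 °C; then 30% H2O2, NaOH, 0 °C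
Reagents that add atoms: hydrogen peroxide OO
Why: In this hydroboration–oxidation boron adds to the terminal C11 and hydrogen reaches C9 from the α face, anti to the axial β-cinnamyl group on C10, which sets C9.

Step 14
Reactants: 20 homoallylic alcohol
Product: 21 C11 PMB ether
Conditions: NaH, PMBCl, Bu4NI (cat.), THF/DMF, 0 °C to rt
Reagents that add atoms: 4-methoxybenzyl chloride COc1ccc(CCl)cc1
Why: Williamson etherification gives a protecting group orthogonal to TBS, TES and TMSE.

Step 15
Reactants: 21 C11 PMB ether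
Product: 23 C2 aldehyde, via vicinal diol 22 (not isolated)
Conditions: OsO4 (2 mol%), NaIO4, 2,6-lutidine, dioxane/H2O, rt
Reagents that add atoms: osmium tetroxide O=[Os](=O)(=O)=O; sodium periodate [Na+].[O-]I(=O)(=O)=O
Why: Lemieux–Johnson cleavage takes the accessible styrene alkene in preference to the hindered C7=C8 alkene, which is deactivated by the allylic silyl ether.

Step 16
Reactants: 23 C2 aldehyde
Product: 24 C2 carboxylic acid
Conditions: NaClO2, NaH2PO4, 2-methylbut-2-ene, t-BuOH/H2O, rt
Reagents that add atoms: sodium chlorite [Na+].[O-]Cl=O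
Why: Pinnick oxidation is selective for the aldehyde, and the scavenger protects the ring alkene from HOCl.

Step 17
Reactants: 24 C2 carboxylic acid
Product: 25 7α-iodo δ-lactone (O8 β, C17 methyl α)
Conditions: I2, NaHCO3, MeCN, 0 °C, dark
Reagents that add atoms: iodine II
Why: In this 6-exo iodolactonisation the axial β C1–C2 tether can reach only the β face of the tertiary C8, so trans-diaxial addition sets C8 and closes the second ring.

Step 18
Reactants: 25 7α-iodo δ-lactone
Product: 26 δ-lactone with 6α-OTBS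
Conditions: Bu3SnH, AIBN (cat.), toluene, 80 °C
Reagents that add atoms: none
Why: Radical chain dehalogenation turns C7 into CH2 without touching lactone, ester or ethers.

Step 19
Reactants: 26 δ-lactone with 6α-OTBS
Product: 27 6α-alcohol
Conditions: HF·pyridine, pyridine, THF, 0 °C to rt
Reagents that add atoms: none
Why: Buffered acidic desilylation removes the TBS ether and leaves the TMSE ester, PMB ether and tertiary-alkyl lactone intact.

Step 20
Reactants: 27 6α-alcohol
Product: 28 bridged C6 ketone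
Conditions: Dess–Martin periodinane, CH2Cl2, rt
Reagents that add atoms: none
Why: Dess–Martin oxidation works under non-basic conditions, so the β-acyloxy ketone does not eliminate, and the equatorial β C4 unit is the stable C5 configuration in the bicycle.

Step 21
Reactants: 28 bridged C6 ketone
Product: 29 6β-alcohol (6R)
Conditions: ketoreductase (NADPH-dependent short-chain dehydrogenase/reductase, variant taken from a panel), NADP+ (cat.), i-PrOH (10 vol%), DMSO (5 vol%), KH2PO4/K2HPO4 buffer pH 7.0, 30 °C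
Reagents that add atoms: none
Why: In this biocatalytic ketone reduction the ketoreductase delivers hydride to the open exo (α) face, which is also the intrinsic bias of the bicyclo[3.3.1] ketone; it releases a neutral endo alcohol at pH 7, which sets C6 and suppresses acyl migration to O6.

Step 22
Reactants: 29 6β-alcohol
Product: 30 6β-OTES lactone
Conditions: TESOTf, 2,6-lutidine, CH2Cl2, −78 °C
Reagents that add atoms: triethylsilyl triflate CC[Si](CC)(CC)OS(=O)(=O)C(F)(F)F
Why: Immediate low-temperature silylation caps O6 before it can attack the C2 lactone or the C3 ester.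

Step 23
Reactants: 30 6β-OTES lactone
Product: 31 C11 primary alcohol
Conditions: DDQ, CH2Cl2/pH 7 buffer, 0 °C
Reagents that add atoms: none
Why: Oxidative PMB cleavage is neutral and orthogonal to TES, TMSE and the lactone.

Step 24
Reactants: 31 C11 primary alcohol
Product: 32 C11 aldehyde
Conditions: Dess–Martin periodinane, CH2Cl2, 0 °C to rt
Reagents that add atoms: none
Why: Dess–Martin oxidation gives the β-acyloxy aldehyde without base, and the equatorial formyl group is the stable C9 configuration.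

Step 25
Reactants: 32 C11 aldehyde; 33 methyl vinyl ketone
Product: 34 (11S)-β-hydroxy vinyl ketone
Conditions: (R,R)-ProPhenol (2,6-bis[[2-(hydroxydiphenylmethyl)pyrrolidin-1-yl]methyl]-4-methylphenol, 10 mol%), Et2Zn (20 mol%), 4 Å MS, THF, 0 °C
Reagents that add atoms: none
Why: In this direct catalytic asymmetric aldol the dinuclear zinc catalyst forms the methyl-side enolate of methyl vinyl ketone and selects the aldehyde face, so C11 is set by the catalyst rather than by the nearly symmetric surroundings of C9.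

Step 26
Reactants: 34 (11S)-β-hydroxy vinyl ketone
Product: 35 6-O-TES TMSE ester of the target (11S,13R)
Conditions: MeMgBr (3.5 equiv), CH2Cl2/Et2O, −78 °C; aq. NH4Cl
Reagents that add atoms: methylmagnesium bromide C[Mg]Br
Why: In this chelation-controlled Grignard 1,2-addition the magnesium alkoxide of O11 chelates the C13 carbonyl and methyl adds axially to the six-membered chelate; vinyl and the ring stay equatorial, which gives the 1,3-syn diol and sets C13.

Step 27
Reactants: 35 6-O-TES TMSE ester of the target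
Product: 36 target CNP0297019.1
Conditions: Bu4NF/AcOH (1:1), THF, 0 °C to rt; work-up at pH 5, cold
Reagents that add atoms: none
Why: Buffered fluoride cleaves the TES ether and fragments the TMSE ester (β-silyl elimination) near neutrality, so the δ-lactone, the tertiary allylic alcohol and the free 6-OH/CO2H pair survive.

## Compound list
1 | 2-(trimethylsilyl)ethanol | C[Si](C)(C)CCO | starting material
2 | isobutyryl chloride | CC(C)C(=O)Cl | starting material
3 | TMSE 2-methylpropanoate | CC(C)C(=O)OCC[Si](C)(C)C | intermediate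
4 | 2-methyl-1-(trimethylsilyloxy)-1-[2-(trimethylsilyl)ethoxy]prop-1-ene | CC(C)=C(O[Si](C)(C)C)OCC[Si](C)(C)C | intermediate
5 | cyclohex-2-en-1-one | O=C1C=CCCC1 | starting material
6 | C9 trimethylsilyl enol ether of 7 (not isolated) | C[Si](C)(C)OC1=C[C@H](C(C)(C)C(=O)OCC[Si](C)(C)C)CCC1 | intermediate
7 | TMSE 2-methyl-2-[(1R)-3-oxocyclohexyl]propanoate | O=C1CCC[C@@H](C(C)(C)C(=O)OCC[Si](C)(C)C)C1 | intermediate
8 | C8-(phenylselanyl) ketone, C8 epimers | O=C1C([Se]c2ccccc2)CC[C@@H](C(C)(C)C(=O)OCC[Si](C)(C)C)C1 | intermediate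
9 | C8-methyl-C8-(phenylselanyl) ketone, C8 epimers | O=C1C(C)([Se]c2ccccc2)CC[C@@H](C(C)(C)C(=O)OCC[Si](C)(C)C)C1 | intermediate
10 | selenoxide of 9 (not isolated) | O=C1C(C)([Se](=O)c2ccccc2)CC[C@@H](C(C)(C)C(=O)OCC[Si](C)(C)C)C1 | intermediate
11 | TMSE 2-methyl-2-[(1R)-4-methyl-5-oxocyclohex-3-en-1-yl]propanoate | O=C1C(C)=CC[C@@H](C(C)(C)C(=O)OCC[Si](C)(C)C)C1 | intermediate
12 | (E)-cinnamyl bromide | BrC/C=C/c1ccccc1 | starting material
13 | C10-cinnamyl enone, cinnamyl α | O=C1C(C)=CC[C@@H](C(C)(C)C(=O)OCC[Si](C)(C)C)[C@@H]1C/C=C/c1ccccc1 | intermediate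
14 | C10-quaternary enone, C20 α, cinnamyl β | O=C1C(C)=CC[C@@H](C(C)(C)C(=O)OCC[Si](C)(C)C)[C@@]1(C)C/C=C/c1ccccc1 | intermediate
15 | C9-O-TBS dienol ether | CC(C)(C)[Si](C)(C)OC1=C(C)C=C[C@@H](C(C)(C)C(=O)OCC[Si](C)(C)C)[C@@]1(C)C/C=C/c1ccccc1 | intermediate
16 | 6α-hydroxy enone | O=C1C(C)=C[C@H](O)[C@@H](C(C)(C)C(=O)OCC[Si](C)(C)C)[C@@]1(C)C/C=C/c1ccccc1 | intermediate
17 | 6α-OTBS enone | O=C1C(C)=C[C@H](O[Si](C)(C)C(C)(C)C)[C@@H](C(C)(C)C(=O)OCC[Si](C)(C)C)[C@@]1(C)C/C=C/c1ccccc1 | intermediate
18 | C9-methylene diene | C=C1C(C)=C[C@H](O[Si](C)(C)C(C)(C)C)[C@@H](C(C)(C)C(=O)OCC[Si](C)(C)C)[C@@]1(C)C/C=C/c1ccccc1 | intermediate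
19 | C11 B-alkyl-9-borabicyclo[3.3.1]nonane (not isolated) | C([C@H]1C(C)=C[C@H](O[Si](C)(C)C(C)(C)C)[C@@H](C(C)(C)C(=O)OCC[Si](C)(C)C)[C@@]1(C)C/C=C/c1ccccc1)B1C2CCCC1CCC2 | intermediate
20 | homoallylic alcohol, C11H2OH β, H9 α | OC[C@H]1C(C)=C[C@H](O[Si](C)(C)C(C)(C)C)[C@@H](C(C)(C)C(=O)OCC[Si](C)(C)C)[C@@]1(C)C/C=C/c1ccccc1 | intermediate
21 | C11 PMB ether | COc1ccc(COC[C@H]2C(C)=C[C@H](O[Si](C)(C)C(C)(C)C)[C@@H](C(C)(C)C(=O)OCC[Si](C)(C)C)[C@@]2(C)C/C=C/c2ccccc2)cc1 | intermediate
22 | vicinal diol from the cinnamyl alkene (not isolated) | COc1ccc(COC[C@H]2C(C)=C[C@H](O[Si](C)(C)C(C)(C)C)[C@@H](C(C)(C)C(=O)OCC[Si](C)(C)C)[C@@]2(C)CC(O)C(O)c2ccccc2)cc1 | intermediate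
23 | C2 aldehyde | COc1ccc(COC[C@H]2C(C)=C[C@H](O[Si](C)(C)C(C)(C)C)[C@@H](C(C)(C)C(=O)OCC[Si](C)(C)C)[C@@]2(C)CC=O)cc1 | intermediate
24 | C2 carboxylic acid | COc1ccc(COC[C@H]2C(C)=C[C@H](O[Si](C)(C)C(C)(C)C)[C@@H](C(C)(C)C(=O)OCC[Si](C)(C)C)[C@@]2(C)CC(=O)O)cc1 | intermediate
25 | 7α-iodo δ-lactone | COc1ccc(COC[C@@H]2[C@]3(C)CC(=O)O[C@@]2(C)[C@H](I)[C@H](O[Si](C)(C)C(C)(C)C)[C@H]3C(C)(C)C(=O)OCC[Si](C)(C)C)cc1 | intermediate
26 | δ-lactone, 6α-OTBS | COc1ccc(COC[C@@H]2[C@]3(C)CC(=O)O[C@@]2(C)C[C@H](O[Si](C)(C)C(C)(C)C)[C@H]3C(C)(C)C(=O)OCC[Si](C)(C)C)cc1 | intermediate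
27 | 6α-alcohol | COc1ccc(COC[C@@H]2[C@]3(C)CC(=O)O[C@@]2(C)C[C@H](O)[C@H]3C(C)(C)C(=O)OCC[Si](C)(C)C)cc1 | intermediate
28 | bridged C6 ketone | COc1ccc(COC[C@@H]2[C@]3(C)CC(=O)O[C@@]2(C)CC(=O)[C@H]3C(C)(C)C(=O)OCC[Si](C)(C)C)cc1 | intermediate
29 | 6β-alcohol | COc1ccc(COC[C@@H]2[C@]3(C)CC(=O)O[C@@]2(C)C[C@@H](O)[C@H]3C(C)(C)C(=O)OCC[Si](C)(C)C)cc1 | intermediate
30 | 6β-OTES lactone | COc1ccc(COC[C@@H]2[C@]3(C)CC(=O)O[C@@]2(C)C[C@@H](O[Si](CC)(CC)CC)[C@H]3C(C)(C)C(=O)OCC[Si](C)(C)C)cc1 | intermediate
31 | C11 primary alcohol | OC[C@@H]1[C@]2(C)CC(=O)O[C@@]1(C)C[C@@H](O[Si](CC)(CC)CC)[C@H]2C(C)(C)C(=O)OCC[Si](C)(C)C | intermediate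
32 | C11 aldehyde | O=C[C@@H]1[C@]2(C)CC(=O)O[C@@]1(C)C[C@@H](O[Si](CC)(CC)CC)[C@H]2C(C)(C)C(=O)OCC[Si](C)(C)C | intermediate
33 | methyl vinyl ketone | CC(=O)C=C | starting material
34 | (11S)-β-hydroxy vinyl ketone | C=CC(=O)C[C@H](O)[C@@H]1[C@]2(C)CC(=O)O[C@@]1(C)C[C@@H](O[Si](CC)(CC)CC)[C@H]2C(C)(C)C(=O)OCC[Si](C)(C)C | intermediate
35 | 6-O-TES TMSE ester of the target | C=C[C@](C)(O)C[C@H](O)[C@@H]1[C@]2(C)CC(=O)O[C@@]1(C)C[C@@H](O[Si](CC)(CC)CC)[C@H]2C(C)(C)C(=O)OCC[Si](C)(C)C | intermediate
36 | CNP0297019.1 | C=C[C@](C)(O)C[C@H](O)[C@@H]1[C@]2(C)CC(=O)O[C@@]1(C)C[C@@H](O)[C@H]2C(C)(C)C(=O)O | target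

## Step count and risks

Total step count: 27. Longest linear sequence: 27.

**Step 13.** The hydroboration may fail because the exocyclic alkene is hindered and conjugated, and 9-BBN might also touch the cinnamyl alkene or add with poor face selectivity.
- The fallback sets out from 17 and comes back at 20. It brings in C11 at the aldehyde level instead.
- (Methoxy)(trimethylsilyl)methyllithium, made from MeOCH2SiMe3 and s-BuLi, adds to the C9 carbonyl to give the β-hydroxysilane F1.
- KH triggers Peterson elimination to the methyl dienol ether F2.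
- Oxalic acid on wet silica protonates C9 kinetically from the α face to give the β,γ-unsaturated aldehyde F3.
- F3 is reduced at once with NaBH4 to 20.

**Step 21.** The ketoreductase may not accept so bulky a ketone, or the free 6β-alcohol may lactonise onto C2 or C3.
- The fallback sets out from 28 and comes back at 30.
- It avoids the free alcohol altogether by catalytic hydrosilylation with Et3SiH and RhCl(PPh3)3 in toluene.
- This delivers hydride to the same exo face and gives the TES ether directly. It makes no new compound (F0).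

**Step 25.** The aldol may fail because the aldehyde lies between two quaternary carbons and can lose the C8 carboxylate under the basic zinc catalyst.
- The fallback sets out from 32 and comes back at 35. It builds the chain by allylation and epoxide homologation.
- Keck methallylation with methallyltributylstannane, BINOL and Ti(OiPr)4 gives the (11S)-homoallylic alcohol F4.
- Hydroxyl-directed epoxidation with VO(acac)2 and t-BuOOH gives the syn epoxy alcohol F5.
- Dimethylsulfonium methylide opens the epoxide CH2 and loses Me2S to give the vinyl carbinol 35.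

## Further compounds
F1 | step 13 | β-hydroxysilane from 17 (C9 and C11 epimers) | COC([Si](C)(C)C)C1(O)C(C)=C[C@H](O[Si](C)(C)C(C)(C)C)[C@@H](C(C)(C)C(=O)OCC[Si](C)(C)C)[C@@]1(C)C/C=C/c1ccccc1
F2 | step 13 | methyl dienol ether (E/Z mixture) | COC=C1C(C)=C[C@H](O[Si](C)(C)C(C)(C)C)[C@@H](C(C)(C)C(=O)OCC[Si](C)(C)C)[C@@]1(C)C/C=C/c1ccccc1
F3 | step 13 | β,γ-unsaturated C11 aldehyde, H9 α | O=C[C@H]1C(C)=C[C@H](O[Si](C)(C)C(C)(C)C)[C@@H](C(C)(C)C(=O)OCC[Si](C)(C)C)[C@@]1(C)C/C=C/c1ccccc1
F0 | step 21 | none | none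
F4 | step 25 | (11S)-homoallylic (methallyl) alcohol | C=C(C)C[C@H](O)[C@@H]1[C@]2(C)CC(=O)O[C@@]1(C)C[C@@H](O[Si](CC)(CC)CC)[C@H]2C(C)(C)C(=O)OCC[Si](C)(C)C
F5 | step 25 | syn epoxy alcohol | C1O[C@]1(C)C[C@H](O)[C@@H]2[C@]3(C)CC(=O)O[C@@]2(C)C[C@@H](O[Si](CC)(CC)CC)[C@H]3C(C)(C)C(=O)OCC[Si](C)(C)C
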